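## Retrosynthetic overview

1. The two esters go on last: the C10 hydroxyl is tigloylated first, the C6 hydroxyl is then acylated with 4-acetoxybenzoyl chloride, and the phenol is freed.
2. C5–H and C6–OH (both on the face of the C4 oxygen) come from a C4–O-tethered hydrosilylation and Tamao oxidation of the C5=C6 alkene of a dauca-5,8-diene.
3. Key disconnection C1–C10: a new [2,3]-Wittig ring expansion of a 2-cyclopentenyl-3,6-dihydro-2H-pyran gives the seven-membered ring, the C1 quaternary centre and the C10 carbinol in one step.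
4. The dihydropyran comes from ring-closing metathesis of an allyl ether, made by asymmetric methallylation of a cyclopentenecarbaldehyde (temporary C6 stereocentre, later relayed to C1).
5. Ring order: five-membered ring first (ozonolysis/aldol ring contraction of (R)-terpinen-4-ol, which supplies C4), then the temporary dihydropyran, then the seven-membered ring.

Assumption: (R)-(−)-terpinen-4-ol is used at ≥98% ee (enriched if the purchased lot is lower); locants are daucane numbers (C1 quaternary CMe, C4 carbinol, C5 ring-fusion CH, C6 benzoate carbon, C8=C9 alkene, C10 tiglate carbon) and α means the face of the C4 oxygen, opposite the C1 methyl.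

## Route

Step 1
Reactants: 1 (R)-(−)-terpinen-4-ol; 2 triethylsilyl trifluoromethanesulfonate
Product: 3 triethyl{[(1R)-4-methyl-1-(propan-2-yl)cyclohex-3-en-1-yl]oxy}silane
Conditions: 2,6-lutidine, CH2Cl2, −78 → 0 °C
Reagents that add atoms: triethylsilyl trifluoromethanesulfonate, CC[Si](CC)(CC)OS(=O)(=O)C(F)(F)F
Why: O-silylation of the hindered tertiary alcohol with a silyl triflate masks the C4 oxygen (stereocentre from the chiral pool, untouched) so that the β-oxygenated aldehyde made next cannot undergo retro-aldol cleavage.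

Step 2
Reactants: 3 triethyl{[(1R)-4-methyl-1-(propan-2-yl)cyclohex-3-en-1-yl]oxy}silane; 4 ozone
Product: 6 (3R)-6-oxo-3-(propan-2-yl)-3-[(triethylsilyl)oxy]heptanal, via ozonide 5 (not isolated)
Conditions: O3, CH2Cl2, −78 °C; then PPh3, −78 °C → rt
Reagents that add atoms: ozone, [O-][O+]=O
Why: Ozonolysis with reductive work-up cleaves the only alkene to the 1,6-keto aldehyde and leaves the silyl ether and C4 unchanged.

Step 3
Reactants: 6 (3R)-6-oxo-3-(propan-2-yl)-3-[(triethylsilyl)oxy]heptanal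
Product: 7 (5S)-2-methyl-5-(propan-2-yl)-5-[(triethylsilyl)oxy]cyclopent-1-ene-1-carbaldehyde
Conditions: (PhCH2)2NH2+ CF3CO2− (0.3 equiv), toluene, 50 °C
Reagents that add atoms: none
Why: Ammonium-carboxylate-catalysed intramolecular aldol condensation (the aldehyde enamine adds 5-exo to the methyl ketone, then water is lost from the free tertiary aldol hydroxyl in preference to the silyl ether) contracts the ring to the 2-methylcyclopent-1-enecarbaldehyde.

Step 4
Reactants: 7 (5S)-2-methyl-5-(propan-2-yl)-5-[(triethylsilyl)oxy]cyclopent-1-ene-1-carbaldehyde; 8 4,4,5,5-tetramethyl-2-(2-methylprop-2-en-1-yl)-1,3,2-dioxaborolane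
Product: 10 (1S)-3-methyl-1-{(5S)-2-methyl-5-(propan-2-yl)-5-[(triethylsilyl)oxy]cyclopent-1-en-1-yl}but-3-en-1-ol, via boronic ester 9 (not isolated)
Conditions: (S)-3,3′-bis(2,4,6-triisopropylphenyl)-1,1′-binaphthyl-2,2′-diyl hydrogen phosphate (5 mol%), toluene, −30 °C; then H2O
Reagents that add atoms: 4,4,5,5-tetramethyl-2-(2-methylprop-2-en-1-yl)-1,3,2-dioxaborolane, CC(=C)CB1OC(C)(C)C(C)(C)O1
Why: Chiral phosphoric acid-catalysed allylboration through a chair transition state, in which the (S)-acid directs the methallyl group to the Si face of the aldehyde (the antipodal acid is known to give Re-face attack), sets C6 as S under catalyst control.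

Step 5
Reactants: 10 (1S)-3-methyl-1-{(5S)-2-methyl-5-(propan-2-yl)-5-[(triethylsilyl)oxy]cyclopent-1-en-1-yl}but-3-en-1-ol; 11 3-bromoprop-1-ene
Product: 13 allyl ether of 10 at the C6 oxygen (6S; 4S), via sodium alkoxide 12 (not isolated)
Conditions: NaH, Bu4NI (5 mol%), THF, 0 °C → rt
Reagents that add atoms: 3-bromoprop-1-ene, C=CCBr
Why: Williamson ether synthesis on the secondary alkoxide, where fast alkylation by the allylic bromide at 0 °C outruns 1,5-silyl migration and no stereocentre is touched.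

Step 6
Reactants: 13 allyl ether of 10
Product: 14 (2S)-4-methyl-2-{(5S)-2-methyl-5-(propan-2-yl)-5-[(triethylsilyl)oxy]cyclopent-1-en-1-yl}-3,6-dihydro-2H-pyran
Conditions: second-generation Grubbs catalyst RuCl2(=CHPh)(PCy3)(H2IMes) (3 mol%), CH2Cl2, 40 °C
Reagents that add atoms: none
Why: Ring-closing metathesis of the allyl ether with the 1,1-disubstituted methallyl alkene gives the six-membered cyclic ether with the C8=C9 trisubstituted alkene, the tetrasubstituted cyclopentene being inert.

Step 7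
Reactants: 14 (2S)-4-methyl-2-{(5S)-2-methyl-5-(propan-2-yl)-5-[(triethylsilyl)oxy]cyclopent-1-en-1-yl}-3,6-dihydro-2H-pyran
Product: 17 (3S,8R,8aS)-6,8a-dimethyl-3-(propan-2-yl)-3-[(triethylsilyl)oxy]-1,2,3,5,8,8a-hexahydroazulen-8-ol, via allyllithium 15 (not isolated), via lithium alkoxide 16 (not isolated)
Conditions: sec-butyllithium (1.3 equiv), THF, −78 → −40 °C; then H2O
Reagents that add atoms: none
Why: Proposed new method: sec-butyllithium removes a proton from the ring O–CH2 that is both α-oxy and allylic (C10), and with the cyclopentenyl group axial this ring α-oxyallyl anion lies over C1, so a concerted suprafacial [2,3]-sigmatropic shift (five-membered envelope transition state held inside an unstrained 8-oxabicyclo[3.2.1]octadiene-like array) forms C1–C10 as C6–O breaks and turns the six-membered ether into the seven-membered carbocycle with the new C5=C6 alkene; the bond to C1 forms on the face from which the oxygen leaves, so 6S is relayed to 1S (the face of the C4 oxygen), and because the oxygen has to stay on the C5 side of C10 the alkoxide ends anti to the C1 methyl (10R); the closest known reaction type is the acyclic [2,3]-Wittig rearrangement of bis-allylic ethers and its ring-contraction variant in macrocyclic diallyl ethers, which has not been shown for a ring α-oxyallyl anion of a dihydropyran attacking an exocyclic tetrasubstituted alkene.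

Step 8
Reactants: 17 (3S,8R,8aS)-6,8a-dimethyl-3-(propan-2-yl)-3-[(triethylsilyl)oxy]-1,2,3,5,8,8a-hexahydroazulen-8-ol; 18 (2E)-2-methylbut-2-enoyl chloride
Product: 19 (3S,8R,8aS)-6,8a-dimethyl-3-(propan-2-yl)-3-[(triethylsilyl)oxy]-1,2,3,5,8,8a-hexahydroazulen-8-yl (2E)-2-methylbut-2-enoate
Conditions: pyridine, 4-(dimethylamino)pyridine (10 mol%), CH2Cl2, 0 °C → rt
Reagents that add atoms: (2E)-2-methylbut-2-enoyl chloride, C/C=C(\C)C(Cl)=O
Why: Nucleophile-catalysed acylation of the only free hydroxyl (C10) with the acid chloride, the E geometry of the tiglate coming from the reagent.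

Step 9
Reactants: 19 (3S,8R,8aS)-6,8a-dimethyl-3-(propan-2-yl)-3-[(triethylsilyl)oxy]-1,2,3,5,8,8a-hexahydroazulen-8-yl (2E)-2-methylbut-2-enoate
Product: 20 (3S,8R,8aS)-3-hydroxy-6,8a-dimethyl-3-(propan-2-yl)-1,2,3,5,8,8a-hexahydroazulen-8-yl (2E)-2-methylbut-2-enoate
Conditions: HF·pyridine, pyridine, THF, 0 °C → rt
Reagents that add atoms: none
Why: Buffered fluoride desilylation frees the tertiary C4 hydroxyl without ionising the allylic C–O bond or cleaving the tiglate.

Step 10
Reactants: 20 (3S,8R,8aS)-3-hydroxy-6,8a-dimethyl-3-(propan-2-yl)-1,2,3,5,8,8a-hexahydroazulen-8-yl (2E)-2-methylbut-2-enoate; 21 chlorodimethylsilane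
Product: 23 cyclic siloxane in which SiMe2 links the C4 oxygen to C6 (1,2-oxasilolane; C6–Si and H5 both α; 10-tiglate kept), via dimethylsilyl ether 22 (not isolated)
Conditions: Et3N, CH2Cl2, 0 °C; then Pt2[(CH2=CHSiMe2)2O]3 (Karstedt catalyst, zerovalent platinum, 0.5 mol%), toluene, 60 °C
Reagents that add atoms: chlorodimethylsilane, C[SiH](C)Cl
Why: O-silylation followed by platinum-catalysed intramolecular hydrosilylation (Tamao silicon tether, 5-endo) adds Si–H syn across C5=C6 from the face of the C4 oxygen, so H5 and the C6–Si bond are both α, which fixes C5 and C6.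

Step 11
Reactants: 23 cyclic siloxane; 24 hydrogen peroxide
Product: 25 (3S,3aS,4S,8R,8aS)-3,4-dihydroxy-6,8a-dimethyl-3-(propan-2-yl)-1,2,3,3a,4,5,8,8a-octahydroazulen-8-yl (2E)-2-methylbut-2-enoate
Conditions: KF, KHCO3, THF/MeOH, rt
Reagents that add atoms: hydrogen peroxide, OO
Why: Tamao–Fleming oxidation converts the C6–Si bond into C6–OH with retention and releases the C4 hydroxyl, the mild fluoride/bicarbonate conditions leaving the tiglate and the C8=C9 alkene intact.

Step 12
Reactants: 25 (3S,3aS,4S,8R,8aS)-3,4-dihydroxy-6,8a-dimethyl-3-(propan-2-yl)-1,2,3,3a,4,5,8,8a-octahydroazulen-8-yl (2E)-2-methylbut-2-enoate; 26 4-(chlorocarbonyl)phenyl acetate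
Product: 27 (3S,3aS,4S,8R,8aS)-3-hydroxy-6,8a-dimethyl-8-{[(2E)-2-methylbut-2-enoyl]oxy}-3-(propan-2-yl)-1,2,3,3a,4,5,8,8a-octahydroazulen-4-yl 4-(acetyloxy)benzoate
Conditions: pyridine, 4-(dimethylamino)pyridine (10 mol%), CH2Cl2, 0 °C → rt
Reagents that add atoms: 4-(chlorocarbonyl)phenyl acetate, CC(=O)Oc1ccc(cc1)C(Cl)=O
Why: Nucleophile-catalysed esterification acylates the secondary C6 hydroxyl and not the tertiary C4 hydroxyl (steric differentiation).

Step 13
Reactants: 27 (3S,3aS,4S,8R,8aS)-3-hydroxy-6,8a-dimethyl-8-{[(2E)-2-methylbut-2-enoyl]oxy}-3-(propan-2-yl)-1,2,3,3a,4,5,8,8a-octahydroazulen-4-yl 4-(acetyloxy)benzoate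
Product: 28 (3S,3aS,4S,8R,8aS)-3-hydroxy-6,8a-dimethyl-8-{[(2E)-2-methylbut-2-enoyl]oxy}-3-(propan-2-yl)-1,2,3,3a,4,5,8,8a-octahydroazulen-4-yl 4-hydroxybenzoate (target CNP0273650.6)
Conditions: pyrrolidine (2 equiv), CH2Cl2, 0 °C
Reagents that add atoms: none
Why: Chemoselective aminolysis of the phenolic acetate, which reacts far faster than the alkyl benzoate and the hindered tiglate, frees the phenol.

## Compound list

1 | (R)-(−)-terpinen-4-ol, (1R)-4-methyl-1-(propan-2-yl)cyclohex-3-en-1-ol | CC1=CC[C@@](O)(C(C)C)CC1 | starting material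
2 | triethylsilyl trifluoromethanesulfonate | CC[Si](CC)(CC)OS(=O)(=O)C(F)(F)F | starting material
3 | triethyl{[(1R)-4-methyl-1-(propan-2-yl)cyclohex-3-en-1-yl]oxy}silane | CC1=CC[C@@](O[Si](CC)(CC)CC)(C(C)C)CC1 | intermediate
4 | ozone | [O-][O+]=O | starting material
5 | secondary ozonide of 3 (1,2,4-trioxolane across the former alkene; two diastereomers at the trioxolane carbons) | CC12CC[C@](O[Si](CC)(CC)CC)(C(C)C)CC(OO1)O2 | intermediate (not isolated)
6 | (3R)-6-oxo-3-(propan-2-yl)-3-[(triethylsilyl)oxy]heptanal | O=CC[C@@](O[Si](CC)(CC)CC)(C(C)C)CCC(C)=O | intermediate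
7 | (5S)-2-methyl-5-(propan-2-yl)-5-[(triethylsilyl)oxy]cyclopent-1-ene-1-carbaldehyde | O=CC1=C(C)CC[C@]1(O[Si](CC)(CC)CC)C(C)C | intermediate
8 | 4,4,5,5-tetramethyl-2-(2-methylprop-2-en-1-yl)-1,3,2-dioxaborolane | CC(=C)CB1OC(C)(C)C(C)(C)O1 | starting material
9 | O-pinacolboryl ether of 10 | CC1(C)OB(O[C@@H](CC(C)=C)C2=C(C)CC[C@]2(O[Si](CC)(CC)CC)C(C)C)OC1(C)C | intermediate (not isolated)
10 | (1S)-3-methyl-1-{(5S)-2-methyl-5-(propan-2-yl)-5-[(triethylsilyl)oxy]cyclopent-1-en-1-yl}but-3-en-1-ol | O[C@@H](CC(C)=C)C1=C(C)CC[C@]1(O[Si](CC)(CC)CC)C(C)C | intermediate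
11 | 3-bromoprop-1-ene (allyl bromide) | C=CCBr | starting material
12 | sodium alkoxide of 10 | [Na]O[C@@H](CC(C)=C)C1=C(C)CC[C@]1(O[Si](CC)(CC)CC)C(C)C | intermediate (not isolated)
13 | allyl ether of 10: triethyl{[(1S)-3-methyl-2-[(1S)-3-methyl-1-(prop-2-en-1-yloxy)but-3-en-1-yl]-1-(propan-2-yl)cyclopent-2-en-1-yl]oxy}silane | C=CCO[C@@H](CC(C)=C)C1=C(C)CC[C@]1(O[Si](CC)(CC)CC)C(C)C | intermediate
14 | (2S)-4-methyl-2-{(5S)-2-methyl-5-(propan-2-yl)-5-[(triethylsilyl)oxy]cyclopent-1-en-1-yl}-3,6-dihydro-2H-pyran | CC1=CCO[C@@H](C1)C2=C(C)CC[C@]2(O[Si](CC)(CC)CC)C(C)C | intermediate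
15 | 6-lithio derivative of 14 (lithium on the ring O–CH carbon, C10; configuration at that carbon not fixed) | CC1=CC([Li])O[C@@H](C1)C2=C(C)CC[C@]2(O[Si](CC)(CC)CC)C(C)C | intermediate (not isolated)
16 | lithium alkoxide of 17 | [Li]O[C@@H]1C=C(C)CC=C2[C@]1(C)CC[C@]2(O[Si](CC)(CC)CC)C(C)C | intermediate (not isolated)
17 | (3S,8R,8aS)-6,8a-dimethyl-3-(propan-2-yl)-3-[(triethylsilyl)oxy]-1,2,3,5,8,8a-hexahydroazulen-8-ol | O[C@@H]1C=C(C)CC=C2[C@]1(C)CC[C@]2(O[Si](CC)(CC)CC)C(C)C | intermediate
18 | (2E)-2-methylbut-2-enoyl chloride (tigloyl chloride) | C/C=C(\C)C(Cl)=O | starting material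
19 | (3S,8R,8aS)-6,8a-dimethyl-3-(propan-2-yl)-3-[(triethylsilyl)oxy]-1,2,3,5,8,8a-hexahydroazulen-8-yl (2E)-2-methylbut-2-enoate | C/C=C(\C)C(=O)O[C@@H]1C=C(C)CC=C2[C@]1(C)CC[C@]2(O[Si](CC)(CC)CC)C(C)C | intermediate
20 | (3S,8R,8aS)-3-hydroxy-6,8a-dimethyl-3-(propan-2-yl)-1,2,3,5,8,8a-hexahydroazulen-8-yl (2E)-2-methylbut-2-enoate | C/C=C(\C)C(=O)O[C@@H]1C=C(C)CC=C2[C@]1(C)CC[C@]2(O)C(C)C | intermediate
21 | chlorodimethylsilane | C[SiH](C)Cl | starting material
22 | O-dimethylsilyl (Si–H) ether of 20 at the C4 oxygen | C/C=C(\C)C(=O)O[C@@H]1C=C(C)CC=C2[C@]1(C)CC[C@]2(O[SiH](C)C)C(C)C | intermediate (not isolated)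
23 | cyclic siloxane: SiMe2 bonded to C6 (α) and to the C4 oxygen (1,2-oxasilolane), H5 α, 10-tiglate | C/C=C(\C)C(=O)O[C@@H]1C=C(C)C[C@H]3[C@@H]2[C@]1(C)CC[C@]2(O[Si]3(C)C)C(C)C | intermediate
24 | hydrogen peroxide | OO | starting material
25 | (3S,3aS,4S,8R,8aS)-3,4-dihydroxy-6,8a-dimethyl-3-(propan-2-yl)-1,2,3,3a,4,5,8,8a-octahydroazulen-8-yl (2E)-2-methylbut-2-enoate | C/C=C(\C)C(=O)O[C@@H]1C=C(C)C[C@H](O)[C@@H]2[C@]1(C)CC[C@]2(O)C(C)C | intermediate
26 | 4-(chlorocarbonyl)phenyl acetate (4-acetoxybenzoyl chloride) | CC(=O)Oc1ccc(cc1)C(Cl)=O | starting material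
27 | (3S,3aS,4S,8R,8aS)-3-hydroxy-6,8a-dimethyl-8-{[(2E)-2-methylbut-2-enoyl]oxy}-3-(propan-2-yl)-1,2,3,3a,4,5,8,8a-octahydroazulen-4-yl 4-(acetyloxy)benzoate | C/C=C(\C)C(=O)O[C@@H]1C=C(C)C[C@H](OC(=O)c2ccc(OC(C)=O)cc2)[C@@H]2[C@]1(C)CC[C@]2(O)C(C)C | intermediate
28 | (3S,3aS,4S,8R,8aS)-3-hydroxy-6,8a-dimethyl-8-{[(2E)-2-methylbut-2-enoyl]oxy}-3-(propan-2-yl)-1,2,3,3a,4,5,8,8a-octahydroazulen-4-yl 4-hydroxybenzoate | C/C=C(\C)C(=O)O[C@@H]1C=C(C)C[C@H](OC(=O)c2ccc(O)cc2)[C@@H]2[C@]1(C)CC[C@]2(O)C(C)C | target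

## Step count and risks

Total step count: 13. Longest linear sequence: 13 steps (the route is fully linear from 1).

The three steps most likely to fail are 7, 10 and 4.

Step 7 (the proposed ring expansion). A radical-pair [1,2]-shift to a cyclopentenol or base-induced opening of the dihydropyran could compete with the [2,3]-shift onto a tetrasubstituted alkene. The fallback uses known chemistry, sets out from 13 and comes back at 17, and inverts the order of rearrangement and ring closure. n-Butyllithium in THF at −78 °C removes a proton from the O-allyl CH2 of 13, and the ordinary acyclic [2,3]-Wittig rearrangement gives triene alcohol F3. The quaternary C4 on the central allyl carbon forces C7 to the inside position, so the new trisubstituted alkene has C7 cis to C1, and 6S is again relayed to 1S. C10 is controlled less well here, so the epimer would be separated. Ring-closing metathesis of F3 with second-generation Grubbs catalyst RuCl2(=CHPh)(PCy3)(H2IMes) in CH2Cl2 at 40 °C then closes C8=C9 and gives 17.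

Step 10 (5-endo hydrosilylation of a trisubstituted alkene flanked by two fully substituted carbons). The fallback sets out from 20 and comes back at 25, bypassing 23. BH3·SMe2 in THF at 0 °C first converts the C4 hydroxyl into its alkoxyborane. Hydroboration of C5=C6 then takes place from the α face, which is the face of the boron tether and also the face away from the C1 methyl and C4 isopropyl, and gives cyclic alkoxyborane F4. C8=C9 is deactivated by the allylic ester and by the neopentyl position that boron would have to occupy. Oxidation with NaBO3·4H2O gives 25.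

Step 4 (catalyst control on a hindered, fully substituted enal with a nearby stereocentre). The fallback sets out from 7 and comes back at 10, replacing the asymmetric allylboration by a reagent-controlled ketone reduction. 2-Methylallylmagnesium chloride in THF at −78 °C adds without control and gives 10 mixed with carbinol epimer F1. Dess–Martin periodinane with NaHCO3 oxidises the mixture to dienone F2. Corey–Bakshi–Shibata reduction of F2 (catecholborane, 10 mol% (R)-1-methyl-3,3-diphenyltetrahydro-1H,3H-pyrrolo[1,2-c][1,3,2]oxazaborole, toluene, −78 °C, cyclopentenyl as the large group) returns 10.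

## Further compounds

F1 | step 4 | (1R)-3-methyl-1-{(5S)-2-methyl-5-(propan-2-yl)-5-[(triethylsilyl)oxy]cyclopent-1-en-1-yl}but-3-en-1-ol (C6 epimer of 10) | O[C@H](CC(C)=C)C1=C(C)CC[C@]1(O[Si](CC)(CC)CC)C(C)C
F2 | step 4 | 3-methyl-1-{(5S)-2-methyl-5-(propan-2-yl)-5-[(triethylsilyl)oxy]cyclopent-1-en-1-yl}but-3-en-1-one | O=C(CC(C)=C)C1=C(C)CC[C@]1(O[Si](CC)(CC)CC)C(C)C
F3 | step 7 | (1R)-1-{(1S,2E,3S)-1-methyl-2-(3-methylbut-3-en-1-ylidene)-3-(propan-2-yl)-3-[(triethylsilyl)oxy]cyclopentyl}prop-2-en-1-ol | C=C[C@@H](O)[C@@]1(C)CC[C@](O[Si](CC)(CC)CC)(C(C)C)/C1=C/CC(C)=C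
F4 | step 10 | cyclic alkoxyborane: B–H bonded to C6 (α) and to the C4 oxygen (1,2-oxaborolane), H5 α, 10-tiglate | C/C=C(\C)C(=O)O[C@@H]1C=C(C)C[C@H]3[C@@H]2[C@]1(C)CC[C@]2(OB3)C(C)C
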